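**Plan**

1. Retrosynthetic cuts, in order: C8=O back to C8–OH; the C7–C8 bond of ring B (intramolecular carbonyl-ene); the ester C–O bonds at C3 and C9; C8–C9 (formyl anion equivalent plus a C9 aldehyde); ring A into a C1–C4 silyloxy diene and an (E)-enal by Diels–Alder bonds C4–C5 and C1–C10.
2. Enabling feature: ring B is a 2-isopropenylcyclohexanone. C7 carries C11(=C12)C13 next to carbonyl C8, which is the oxidised retron of a type 1 carbonyl-ene reaction between a C8 aldehyde and a C7=C11 prenyl double bond (hydrogen from C12 to oxygen). The arms C5–C6 and C10–C9 are trans-diequatorial on ring A, so a chair closes the trans-decalin.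
3. Forward order: ring A by Diels–Alder; one-carbon extension at C9 with a dithiane (masked C8 aldehyde); C3 ketone to alcohol; two esterifications; unmasking; ring B by the ene reaction; oxidation at C8.
4. Stereochemistry: C4, C5 and C10 arise together in one catalytic enantioselective endo Diels–Alder; C9 is relayed from C10/C5 (Felkin–Anh); C3 is set under thermodynamic control (equatorial); C7 comes from the chair ene transition state (equatorial, also the stable epimer next to C8=O).

Key step: step 11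

Remark on labels: eremophilane atom labels are kept for all intermediates (C1–C10 ring carbons, C5 quaternary, C10 ring-fusion CH, C14 = methyl on C5, C15 = methyl on C4, C11–C13 = isopropenyl on C7, C8 = ketone, C9 = acyloxy carbon); β is the face of C14.

Assumption: the (S)-configured oxazaborolidinium catalyst is taken to be the enantiomer that exposes the C2-Re face of enal 9 (needed for 4R,5R,10R); if the binding model assigns the other face, its antipode is meant.

**Route**

Step 1
Reactants: 1 pent-1-en-3-one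
Product: 2 (Z)-triisopropyl(penta-1,3-dien-3-yloxy)silane
Conditions: i-Pr3SiOTf, Et3N, Et2O, 0 °C
Reagents that add atoms: triisopropylsilyl trifluoromethanesulfonate, CC(C)[Si](OS(=O)(=O)C(F)(F)F)(C(C)C)C(C)C
Why: Soft enolisation of the ethyl ketone (silyl enol ether formation with silyl triflate and amine) should give the (Z)-enol ether, i.e. the 2-silyloxy diene with its terminal methyl pointing outward.

Step 2
Reactants: 3 1-bromo-3-methylbut-2-ene + 4 ethynylmagnesium bromide
Product: 5 5-methylhex-4-en-1-yne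
Conditions: CuCl (cat.), THF, 0 °C to rt
Reagents that add atoms: none
Why: Copper-catalysed coupling of an alkynyl Grignard reagent with a primary allylic bromide should proceed at the unsubstituted carbon and give the skipped enyne.

Step 3
Reactants: 5 5-methylhex-4-en-1-yne
Product: 8 (E)-3,6-dimethylhepta-2,5-dien-1-ol, via alkenylalane 6 (not isolated), via lithium alkenylaluminate 7 (not isolated)
Conditions: Me3Al, Cp2ZrCl2 (cat.), CH2Cl2, 0 °C to rt; n-BuLi, THF, −78 °C; (CH2O)n, −78 °C to rt
Reagents that add atoms: trimethylaluminium, C[Al](C)C; formaldehyde from paraformaldehyde, C=O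
Why: Zirconium-catalysed carboalumination adds methyl and aluminium syn across the terminal alkyne, and hydroxymethylation of the aluminate with retention fixes the (E) geometry (C14 methyl cis to the new CH2OH).

Step 4
Reactants: 8 (E)-3,6-dimethylhepta-2,5-dien-1-ol
Product: 9 (E)-3,6-dimethylhepta-2,5-dienal
Conditions: MnO2, CH2Cl2, rt
Reagents that add atoms: none
Why: Allylic oxidation with MnO2 is chemoselective and should leave both double bonds in place and unisomerised.

Step 5
Reactants: 2 (Z)-triisopropyl(penta-1,3-dien-3-yloxy)silane + 9 (E)-3,6-dimethylhepta-2,5-dienal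
Product: 10 (1R,5R,6R)-5,6-dimethyl-6-(3-methylbut-2-en-1-yl)-4-[(triisopropylsilyl)oxy]cyclohex-3-ene-1-carbaldehyde
Conditions: N-protonated (S)-3,3-diphenyl-1-(2-methylphenyl)tetrahydropyrrolo[1,2-c][1,3,2]oxazaborole triflimide, [C24H25BNO][N(SO2CF3)2] (20 mol %), CH2Cl2, −78 to −40 °C; Et3N quench
Reagents that add atoms: none
Why: Proposed new method: the cationic boron Lewis acid binds the formyl oxygen of s-trans 9 and lowers its LUMO, so the enol-ether terminus C4 of diene 2 bonds to the fully substituted β-carbon C5 in a concerted but strongly asynchronous endo [4+2] transition state that then closes C1–C10; the silyloxy group dictates the para regiochemistry, the outward methyl of the (Z)-diene together with the endo formyl group places C15, C14 and C9 all cis, and the catalyst blocks one enal face; the closest known reactions are oxazaborolidinium-catalysed enantioselective Diels–Alder additions of 2-silyloxydienes to α-substituted or β-monosubstituted enals and the racemic strong-Lewis-acid Diels–Alder of hindered 2-silyloxydienes with β,β-disubstituted enones, whereas an enantioselective case with an acyclic β,β-disubstituted enal forming a quaternary carbon is not known.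

Step 6
Reactants: 10 (1R,5R,6R)-5,6-dimethyl-6-(3-methylbut-2-en-1-yl)-4-[(triisopropylsilyl)oxy]cyclohex-3-ene-1-carbaldehyde + 11 1,3-dithiane
Product: 14 (2R,3S,4R)-4-[(S)-1,3-dithian-2-yl(hydroxy)methyl]-2,3-dimethyl-3-(3-methylbut-2-en-1-yl)cyclohexan-1-one, via 2-lithio-1,3-dithiane 12 (not isolated), via silyl enol ether carbinol 13 (not isolated)
Conditions: 11, n-BuLi, THF, −30 °C; 10, −78 °C; then AcOH, n-Bu4NF, 0 °C
Reagents that add atoms: none
Why: Felkin–Anh addition of the dithiane anion (formyl anion equivalent) anti to the quaternary C5 should set C9 as S, and buffered fluoride then cleaves the silyl enol ether with protonation at C2, so C4 is not touched.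

Step 7
Reactants: 14 (2R,3S,4R)-4-[(S)-1,3-dithian-2-yl(hydroxy)methyl]-2,3-dimethyl-3-(3-methylbut-2-en-1-yl)cyclohexan-1-one
Product: 15 (1R,2R,3R,4R)-4-[(S)-1,3-dithian-2-yl(hydroxy)methyl]-2,3-dimethyl-3-(3-methylbut-2-en-1-yl)cyclohexan-1-ol
Conditions: SmI2, H2O, Et3N, THF, 0 °C
Reagents that add atoms: none
Why: Electron-transfer reduction (dissolving-metal type, via ketyl and carbanion protonation) should give the thermodynamically favoured equatorial 3α-alcohol, whereas hydride would attack from the equatorial side because the axial C14 methyl is 1,3-diaxial to the axial trajectory.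

Step 8
Reactants: 15 (1R,2R,3R,4R)-4-[(S)-1,3-dithian-2-yl(hydroxy)methyl]-2,3-dimethyl-3-(3-methylbut-2-en-1-yl)cyclohexan-1-ol + 16 (Z)-2-methylbut-2-enoic acid
Product: 18 (1R,2R,3R,4R)-4-[(S)-1,3-dithian-2-yl(hydroxy)methyl]-2,3-dimethyl-3-(3-methylbut-2-en-1-yl)cyclohexyl (Z)-2-methylbut-2-enoate, via angelic 2,4,6-trichlorobenzoic anhydride 17 (not isolated)
Conditions: 16, 2,4,6-Cl3C6H2COCl, Et3N, toluene, rt; then 15, DMAP, rt
Reagents that add atoms: none
Why: Yamaguchi esterification transfers the angeloyl group without Z-to-E isomerisation, and the equatorial C3 hydroxyl should react well before the C9 hydroxyl, which is wedged between the dithiane and C10.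

Step 9
Reactants: 18 (1R,2R,3R,4R)-4-[(S)-1,3-dithian-2-yl(hydroxy)methyl]-2,3-dimethyl-3-(3-methylbut-2-en-1-yl)cyclohexyl (Z)-2-methylbut-2-enoate + 19 (E)-3-methylpent-2-enoic acid
Product: 21 (1R,2R,3R,4R)-4-[(S)-1,3-dithian-2-yl{[(E)-3-methylpent-2-enoyl]oxy}methyl]-2,3-dimethyl-3-(3-methylbut-2-en-1-yl)cyclohexyl (Z)-2-methylbut-2-enoate, via pentenoic 2,4,6-trichlorobenzoic anhydride 20 (not isolated)
Conditions: 19, 2,4,6-Cl3C6H2COCl, Et3N, toluene, rt; then 18, DMAP, 50 °C
Reagents that add atoms: none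
Why: Yamaguchi esterification under forcing conditions should acylate the remaining hindered C9 hydroxyl with retention, the (E)-enoyl group being the stable geometry.

Step 10
Reactants: 21 (1R,2R,3R,4R)-4-[(S)-1,3-dithian-2-yl{[(E)-3-methylpent-2-enoyl]oxy}methyl]-2,3-dimethyl-3-(3-methylbut-2-en-1-yl)cyclohexyl (Z)-2-methylbut-2-enoate
Product: 22 (1R,2R,3R,4R)-2,3-dimethyl-3-(3-methylbut-2-en-1-yl)-4-[(S)-1-{[(E)-3-methylpent-2-enoyl]oxy}-2-oxoethyl]cyclohexyl (Z)-2-methylbut-2-enoate
Conditions: MeI, CaCO3, MeCN/H2O (4:1), 45 °C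
Reagents that add atoms: water, O
Why: Alkylative dithioacetal hydrolysis (S-methylation, then water) frees the C8 aldehyde without any oxidant, so the prenyl and enoate double bonds and the C9 centre should survive.

Step 11
Reactants: 22 (1R,2R,3R,4R)-2,3-dimethyl-3-(3-methylbut-2-en-1-yl)-4-[(S)-1-{[(E)-3-methylpent-2-enoyl]oxy}-2-oxoethyl]cyclohexyl (Z)-2-methylbut-2-enoate
Product: 23 (3R,4R,5R,7S,8S,9S,10R)-3-angeloyloxy-8-hydroxy-9-[(E)-3-methylpent-2-enoyloxy]-10αH-eremophil-11-ene
Conditions: Me2AlCl (2.5 equiv), CH2Cl2, −78 to −20 °C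
Reagents that add atoms: none
Why: Me2AlCl binds the formyl oxygen of 22, and C8 attacks C7 of the trisubstituted C7=C11 double bond while an allylic hydrogen of a C11 methyl group passes to oxygen in a concerted, asynchronous type 1 carbonyl-ene (Prins-type) process that leaves the isopropenyl group and an aluminium alkoxide; the Al–CH3 bonds scavenge protons, so no acid-driven cation chemistry or isomerisation to the conjugated isopropylidene should follow. The closest known reaction is the Lewis-acid cyclisation of citronellal-type 7-methyloct-6-enals to 2-isopropenylcyclohexanols (isopulegol). Ring B forms by a 6-exo closure (C11 stays outside the ring) through a chair that is trans-fused to ring A because the C5–C6 and C10–C9 arms are trans-diequatorial. C7 is set by that chair, which keeps the reacting C7=C11 unit and the C9 acyloxy group equatorial (7S, isopropenyl α), relayed from C5, C9 and C10; the C8 carbinol (expected equatorial, 8S) is removed in step 12. The step needs regioselectivity for C7 over C11 (charge develops at tertiary C11, and a six- not a seven-membered ring forms) and chemoselectivity over the two enoate esters, both secured by the electron-rich prenyl double bond held 1,6 to the only aldehyde carbon.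

Step 12
Reactants: 23 (3R,4R,5R,7S,8S,9S,10R)-3-angeloyloxy-8-hydroxy-9-[(E)-3-methylpent-2-enoyloxy]-10αH-eremophil-11-ene
Product: 24 (3R,4R,5R,7S,9S,10R)-3-angeloyloxy-9-[(E)-3-methylpent-2-enoyloxy]-10αH-eremophil-11-en-8-one (CNP0301161.1)
Conditions: Dess–Martin periodinane, NaHCO3, CH2Cl2, 0 °C to rt
Reagents that add atoms: none
Why: Dess–Martin oxidation under bicarbonate buffer converts the C8 carbinol to the ketone without base, so C7 and C9 (both already in the equatorial, stable configuration) and the unconjugated isopropenyl group should be kept.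

**Compound list**

1 | pent-1-en-3-one | C=CC(=O)CC | starting material
2 | (Z)-triisopropyl(penta-1,3-dien-3-yloxy)silane | C/C=C(\O[Si](C(C)C)(C(C)C)C(C)C)C=C | intermediate
3 | 1-bromo-3-methylbut-2-ene | CC(C)=CCBr | starting material
4 | ethynylmagnesium bromide | C#C[Mg]Br | starting material
5 | 5-methylhex-4-en-1-yne | C#CCC=C(C)C | intermediate
6 | [(E)-2,5-dimethylhexa-1,4-dien-1-yl]dimethylalane | CC(C)=CC/C(C)=C/[Al](C)C | intermediate
7 | lithium butyl[(E)-2,5-dimethylhexa-1,4-dien-1-yl]dimethylaluminate | [Li+].CCCC[Al-](C)(C)/C=C(\C)CC=C(C)C | intermediate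
8 | (E)-3,6-dimethylhepta-2,5-dien-1-ol | CC(C)=CC/C(C)=C/CO | intermediate
9 | (E)-3,6-dimethylhepta-2,5-dienal | CC(C)=CC/C(C)=C/C=O | intermediate
10 | (1R,5R,6R)-5,6-dimethyl-6-(3-methylbut-2-en-1-yl)-4-[(triisopropylsilyl)oxy]cyclohex-3-ene-1-carbaldehyde | CC(C)=CC[C@]1(C)[C@@H](C)C(O[Si](C(C)C)(C(C)C)C(C)C)=CC[C@H]1C=O | intermediate
11 | 1,3-dithiane | C1CSCSC1 | starting material
12 | 2-lithio-1,3-dithiane | [Li]C1SCCCS1 | intermediate
13 | (S)-(1,3-dithian-2-yl)[(1R,5R,6S)-5,6-dimethyl-6-(3-methylbut-2-en-1-yl)-4-(triisopropylsilyloxy)cyclohex-3-en-1-yl]methanol | CC(C)=CC[C@]1(C)[C@@H](C)C(O[Si](C(C)C)(C(C)C)C(C)C)=CC[C@H]1[C@H](O)C1SCCCS1 | intermediate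
14 | (2R,3S,4R)-4-[(S)-1,3-dithian-2-yl(hydroxy)methyl]-2,3-dimethyl-3-(3-methylbut-2-en-1-yl)cyclohexan-1-one | CC(C)=CC[C@]1(C)[C@@H](C)C(=O)CC[C@H]1[C@H](O)C1SCCCS1 | intermediate
15 | (1R,2R,3R,4R)-4-[(S)-1,3-dithian-2-yl(hydroxy)methyl]-2,3-dimethyl-3-(3-methylbut-2-en-1-yl)cyclohexan-1-ol | CC(C)=CC[C@]1(C)[C@@H](C)[C@H](O)CC[C@H]1[C@H](O)C1SCCCS1 | intermediate
16 | (Z)-2-methylbut-2-enoic acid (angelic acid) | C/C=C(/C)C(=O)O | starting material
17 | (Z)-2-methylbut-2-enoic 2,4,6-trichlorobenzoic anhydride | C/C=C(/C)C(=O)OC(=O)c1c(Cl)cc(Cl)cc1Cl | intermediate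
18 | (1R,2R,3R,4R)-4-[(S)-1,3-dithian-2-yl(hydroxy)methyl]-2,3-dimethyl-3-(3-methylbut-2-en-1-yl)cyclohexyl (Z)-2-methylbut-2-enoate | CC(C)=CC[C@]1(C)[C@@H](C)[C@H](OC(=O)/C(C)=C\C)CC[C@H]1[C@H](O)C1SCCCS1 | intermediate
19 | (E)-3-methylpent-2-enoic acid | CC/C(C)=C/C(=O)O | starting material
20 | (E)-3-methylpent-2-enoic 2,4,6-trichlorobenzoic anhydride | CC/C(C)=C/C(=O)OC(=O)c1c(Cl)cc(Cl)cc1Cl | intermediate
21 | (1R,2R,3R,4R)-4-[(S)-1,3-dithian-2-yl{[(E)-3-methylpent-2-enoyl]oxy}methyl]-2,3-dimethyl-3-(3-methylbut-2-en-1-yl)cyclohexyl (Z)-2-methylbut-2-enoate | CC(C)=CC[C@]1(C)[C@@H](C)[C@H](OC(=O)/C(C)=C\C)CC[C@H]1[C@H](OC(=O)/C=C(\C)CC)C1SCCCS1 | intermediate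
22 | (1R,2R,3R,4R)-2,3-dimethyl-3-(3-methylbut-2-en-1-yl)-4-[(S)-1-{[(E)-3-methylpent-2-enoyl]oxy}-2-oxoethyl]cyclohexyl (Z)-2-methylbut-2-enoate | CC(C)=CC[C@]1(C)[C@@H](C)[C@H](OC(=O)/C(C)=C\C)CC[C@H]1[C@H](OC(=O)/C=C(\C)CC)C=O | intermediate
23 | (3R,4R,5R,7S,8S,9S,10R)-3-angeloyloxy-8-hydroxy-9-[(E)-3-methylpent-2-enoyloxy]-10αH-eremophil-11-ene | C=C(C)[C@@H]1C[C@]2(C)[C@@H](C)[C@H](OC(=O)/C(C)=C\C)CC[C@H]2[C@H](OC(=O)/C=C(\C)CC)[C@H]1O | intermediate
24 | (3R,4R,5R,7S,9S,10R)-3-angeloyloxy-9-[(E)-3-methylpent-2-enoyloxy]-10αH-eremophil-11-en-8-one | C=C(C)[C@@H]1C[C@]2(C)[C@@H](C)[C@H](OC(=O)/C(C)=C\C)CC[C@H]2[C@H](OC(=O)/C=C(\C)CC)C1=O | target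

**Count and risks**

Total steps: 12. Longest linear sequence: 11 steps (3 to 24, steps 2 to 12).

Steps most likely to fail:

Step 5 (bears the label). What may go wrong: the enol-ether terminus of the diene adds 1,2 to the formyl group instead of 1,4; the cycloaddition stalls at the fully substituted β-carbon; or the catalyst does not differentiate the enal faces. Fallback with known chemistry (chelation-controlled Diels–Alder of a chiral α'-alkoxy enone, then excision of the auxiliary), setting out from 6 and 2 and returning at 14: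
- Alkenylalane 6 is quenched with I2 to give (E)-1-iodo-2,5-dimethylhexa-1,4-diene F1.
- Commercial methyl 2,2-dimethyl-1,3-dioxolane-4-carboxylate (whichever enantiomer gives the drawn 1R,5R,6R configuration of F4) is converted with MeNHOMe·HCl and i-PrMgCl into N-methoxy-N,2,2-trimethyl-1,3-dioxolane-4-carboxamide F2.
- Lithium–iodine exchange on F1 (t-BuLi, Et2O, −78 °C) and acylation with F2 give (E)-1-(2,2-dimethyl-1,3-dioxolan-4-yl)-3,6-dimethylhepta-2,5-dien-1-one F3.
- With SnCl4 in CH2Cl2 at −78 °C, the chelate between the ketone oxygen and the adjacent ring oxygen holds the s-cis enone flat, and diene 2 should add endo to the face bearing the dioxolane C–H, giving (2,2-dimethyl-1,3-dioxolan-4-yl)[(1R,5R,6R)-5,6-dimethyl-6-(3-methylbut-2-en-1-yl)-4-(triisopropylsilyloxy)cyclohex-3-en-1-yl]methanone F4.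
- NaBH4 in MeOH gives the carbinol (2,2-dimethyl-1,3-dioxolan-4-yl)[(1R,5R,6S)-5,6-dimethyl-6-(3-methylbut-2-en-1-yl)-4-(triisopropylsilyloxy)cyclohex-3-en-1-yl]methanol F5; either epimer serves.
- Aqueous H5IO6 removes the acetonide, cleaves the triol and hydrolyses the enol ether to (1R,2S,3R)-2,3-dimethyl-2-(3-methylbut-2-en-1-yl)-4-oxocyclohexane-1-carbaldehyde F6.
- One equivalent of 12 at −78 °C adds to the aldehyde of F6 in preference to the hindered ketone and gives 14.

Step 7. What may go wrong: reduction without thermodynamic control (formation of the axial 3β-alcohol), or addition of the ketyl to the prenyl double bond. Fallback setting out from 14 and returning at 15: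
- Li(s-Bu)3BH at −78 °C attacks from the equatorial side and gives the axial alcohol (1S,2R,3R,4R)-4-[(S)-1,3-dithian-2-yl(hydroxy)methyl]-2,3-dimethyl-3-(3-methylbut-2-en-1-yl)cyclohexan-1-ol F7.
- Mitsunobu inversion (4-nitrobenzoic acid, PPh3, diisopropyl azodicarboxylate), to which the hindered C9 hydroxyl should not respond, gives (1R,2R,3R,4R)-4-[(S)-1,3-dithian-2-yl(hydroxy)methyl]-2,3-dimethyl-3-(3-methylbut-2-en-1-yl)cyclohexyl 4-nitrobenzoate F8.
- Methanolysis with K2CO3 in MeOH gives 15.

Step 11. What may go wrong: ionisation to the C11 cation and its capture by chloride or by the C9 ester carbonyl instead of hydrogen transfer, methyl transfer from aluminium to C8, or epimerisation at C9 before closure. Fallback setting out from 22 and returning at 23 (allyl-metal addition in place of the ene reaction):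
- Ene-type chlorination of the prenyl group with hypochlorous acid (Ca(OCl)2, CO2, CH2Cl2/H2O) gives the rearranged allylic chloride (1R,2R,3R,4R)-3-(2-chloro-3-methylbut-3-en-1-yl)-2,3-dimethyl-4-[(S)-1-{[(E)-3-methylpent-2-enoyl]oxy}-2-oxoethyl]cyclohexyl (Z)-2-methylbut-2-enoate F9 (both C7 epimers serve).
- CrCl2 in THF (intramolecular Nozaki–Hiyama–Kishi allylation) forms the allylchromium species, which adds through C7 to the aldehyde in a chair and gives 23; any C8 epimer converges in step 12.

Further compounds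
F1 | step 5 | (E)-1-iodo-2,5-dimethylhexa-1,4-diene | CC(C)=CC/C(C)=C/I
F2 | step 5 | N-methoxy-N,2,2-trimethyl-1,3-dioxolane-4-carboxamide (one enantiomer; hand of the dioxolane not drawn in F2–F5) | CON(C)C(=O)C1COC(C)(C)O1
F3 | step 5 | (E)-1-(2,2-dimethyl-1,3-dioxolan-4-yl)-3,6-dimethylhepta-2,5-dien-1-one | CC(C)=CC/C(C)=C/C(=O)C1COC(C)(C)O1
F4 | step 5 | (2,2-dimethyl-1,3-dioxolan-4-yl)[(1R,5R,6R)-5,6-dimethyl-6-(3-methylbut-2-en-1-yl)-4-(triisopropylsilyloxy)cyclohex-3-en-1-yl]methanone | CC(C)=CC[C@]1(C)[C@@H](C)C(O[Si](C(C)C)(C(C)C)C(C)C)=CC[C@H]1C(=O)C1COC(C)(C)O1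
F5 | step 5 | (2,2-dimethyl-1,3-dioxolan-4-yl)[(1R,5R,6S)-5,6-dimethyl-6-(3-methylbut-2-en-1-yl)-4-(triisopropylsilyloxy)cyclohex-3-en-1-yl]methanol | CC(C)=CC[C@]1(C)[C@@H](C)C(O[Si](C(C)C)(C(C)C)C(C)C)=CC[C@H]1C(O)C1COC(C)(C)O1
F6 | step 5 | (1R,2S,3R)-2,3-dimethyl-2-(3-methylbut-2-en-1-yl)-4-oxocyclohexane-1-carbaldehyde | CC(C)=CC[C@]1(C)[C@@H](C)C(=O)CC[C@H]1C=O
F7 | step 7 | (1S,2R,3R,4R)-4-[(S)-1,3-dithian-2-yl(hydroxy)methyl]-2,3-dimethyl-3-(3-methylbut-2-en-1-yl)cyclohexan-1-ol | CC(C)=CC[C@]1(C)[C@@H](C)[C@@H](O)CC[C@H]1[C@H](O)C1SCCCS1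
F8 | step 7 | (1R,2R,3R,4R)-4-[(S)-1,3-dithian-2-yl(hydroxy)methyl]-2,3-dimethyl-3-(3-methylbut-2-en-1-yl)cyclohexyl 4-nitrobenzoate | CC(C)=CC[C@]1(C)[C@@H](C)[C@H](OC(=O)c2ccc(cc2)[N+](=O)[O-])CC[C@H]1[C@H](O)C1SCCCS1
F9 | step 11 | (1R,2R,3R,4R)-3-(2-chloro-3-methylbut-3-en-1-yl)-2,3-dimethyl-4-[(S)-1-{[(E)-3-methylpent-2-enoyl]oxy}-2-oxoethyl]cyclohexyl (Z)-2-methylbut-2-enoate | C=C(C)C(Cl)C[C@]1(C)[C@@H](C)[C@H](OC(=O)/C(C)=C\C)CC[C@H]1[C@H](OC(=O)/C=C(\C)CC)C=O
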